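## Structural features

Target 20 is an eudesmane, and eudesmane numbering is used throughout. Ring A (C1–C2–C3–C4–C5–C10) and ring B (C5–C6–C7–C8–C9–C10) share the C5–C10 bond, where C10 is a quaternary stereocentre bearing a methyl group (C14) and C5 is an sp2 carbon of the trisubstituted C5=C6 alkene. Ring A carries two adjacent oxygenated stereocentres: the secondary angelate at C3 (S, 3β, equatorial) and the tertiary allylic alcohol at C4 (R, 4β-OH axial, 4α-CH3 = C15 equatorial). Both oxygens are cis and lie on the face of the C10 methyl group (10S), so the 4-OH is 1,3-diaxial to it. C7 (R) in ring B carries the acrylate unit C11(=C13H2)–C12O2CH3, is 1,4-cis to C14 and is doubly allylic. The fragile groups are: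
- the angelate, which isomerises from Z to E under nucleophilic or acidic conditions;
- the tertiary allylic alcohol, which can ionise, transpose or dehydrate;
- the skipped diene C5=C6–C7–C11=C13, which can slip into conjugation;
- the acrylate, which is a Michael acceptor and labile to hydride.

C7 and C10 are the easy part, because a p-menthane from the chiral pool maps onto ring B. The real difficulty is the C3–C4–C5=C6 array. It is a cis-diol on the more hindered β face, its tertiary centre sits next to an alkene held out of conjugation, and any intermediate with a C3 ketone and a C4–H or C4=C5 bond falls into the Δ4-3-ketone sink. The key step exploits the fact that C3 and C4 of ring A are directly bonded and both oxygenated, and that C4 bears a methyl group and is bound to the sp2 carbon C5. At the C3-ketone level ring A is therefore a cyclic acyloin, and its C3–C4 bond can be made by polarity-reversed addition of a C3 aldehyde to a C4 methyl ketone already attached to C5=C6, under 1,3-control from C10.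

## Logic of the disconnections

**20 ⇒ 16 (through 19, 18 and 17).** The O–CH3 bond of the ester and the C12–O bonds are cut, so C12 returns to a methyl group. The acrylate would accept carbenes and enolates and would be reduced by aluminium hydrides, so it cannot pass through the earlier steps. The side chain becomes an inert isopropenyl group that comes free with the chiral pool. The forward step must take a hydrogen from C12 and not from the doubly allylic C7, and must spare the angelate and the tertiary alcohol.

**16 ⇒ 13 + 14.** The acyl–oxygen bond at C3–O is cut. The isomerisation-prone ester is kept away from base, hydride and carbene. The gain is a free diol and a commercial acid. The forward step must select the secondary over the tertiary hydroxyl group and retain the Z geometry.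

**13 ⇒ 12.** The C3–H bond is cut. This turns the diol into an acyloin and removes one stereocentre. The hydride must arrive on the α face of C3.

**12 ⇒ 11 (key).** The ring bond C3–C4 is cut between the two oxygenated carbons. Ring A opens and C4 loses its stereocentre. What remains is a monocyclic cyclohexene that already holds C5=C6, C7 and C10, with a 3-oxopropyl chain on C10 and an acetyl group on C5. In one sentence, a carbene-catalysed intramolecular crossed benzoin reaction of the monocyclic keto aldehyde 11 closes ring A at C3–C4. That sentence does not describe an annulation through C10–C1 and C4=C5. The forward step must add C3 as an acyl anion equivalent to the carbonyl carbon C4 and not to C6, on the face that places oxygen syn to C14.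

**11 ⇒ 7 + 8 (through 10 and 9).** The C4–C5 bond is cut, and the oxidation level at C3 is adjusted from ester to aldehyde. C4 and C15 arrive as a masked acetyl unit, so the ketone stays hidden while the ester is reduced. The demand is a cross-coupling at an alkenyl carbon next to a quaternary centre.

**7 ⇒ 6.** The C5–O bond is cut. Because C10 is quaternary, the C5 ketone can enolise only towards C6, and this fixes the alkene position without any selectivity problem. The ketone must be deprotonated in the presence of the ester.

**6 ⇒ 1 + 3 (2 as controller, through 5 and 4).** The C10–C1 bond is cut. This returns to a chiral-pool ketone that supplies ring B, C7 and C14, plus a three-carbon acceptor for C1–C3. The chain must enter trans to the isopropenyl group, against the intrinsic axial preference of the ring, so an external chiral controller is needed.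

## Other disconnections considered

**Alternative 1:** cut C10–C1 and C4=C5 (Robinson annulation, the first plan that comes to mind).
- Forward: the enamine or enolate of 1 would be added to ethyl vinyl ketone and the product closed by aldol condensation to (+)-α-cyperone A1. Deprotonation at C6 to the linear dienolate and attack of an oxygen electrophile at C4 would then have to give 12.
- Step count: on paper this is about two steps shorter.
- Objection: the ring closure ends in the conjugated Δ4-3-ketone, the thermodynamic sink of this ring system, in which neither the C4 carbinol nor the C5=C6 alkene exists. Both would have to be won back in a single contra-thermodynamic oxidation.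
- Selectivity: three nucleophilic sites compete in that oxidation (C2 through the cross-conjugated enolate, C4 and C6 through the linear one). The electrophile must enter on the β face, 1,3-syn to C14. The product is an enolisable α-ketol that stays exposed to strong base and oxidant.
- Verdict: the ring-forming step settles none of the C3/C4/C5=C6 problem. In the chosen plan the closure of ring A itself creates C4 with the alkene already in place.

**Alternative 2:** cut C9–C10 (dearomatisation of ring A).
- Forward: the phenoxide of bromide A2 would be alkylated intramolecularly at the para carbon C10 to give the cross-conjugated dienone A3.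
- Regiochemistry: the chain sits on C5, between two methyl-bearing ring carbons. Closure onto C10 (para to O⁻) and onto C4 (ortho to O⁻) are both six-membered and sterically alike, so the regiochemistry has no structural bias.
- Stereocontrol: C10 would be set only by remote 1,4-induction from C7.
- Access: the 1,2,3,4-tetrasubstituted arene A2, with its stereocentre in the chain, needs a long preparation.
- Verdict: A3 still lacks the C4 carbinol and the C5=C6 alkene, so it needs selective saturation of C1=C2 and then the same deconjugative oxidation as Alternative 1. The dearomatisation spends its power on C10, the easy centre.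

**Alternative 3:** cut C4–C5.
- Forward: intramolecular alkenyl-metal addition (Nozaki–Hiyama–Kishi type or halogen–lithium exchange) of the C5 iodide to the C4 methyl ketone in A4, to give silyl ether A5.
- C3: it would have to be set beforehand in an open chain remote from C10 by a separate asymmetric oxygenation, which costs several steps.
- Reactivity: ketones are poor acceptors for alkenylchromium species. An α-silyloxy methyl ketone is prone to enolisation by an alkenyllithium. The nucleophilic carbon is flanked by the quaternary C10.
- C4: in the closing ring both the cis and the trans O/O arrangements are gauche, so chelation would not distinguish the two faces of C4.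
- Verdict: the chosen plan makes the hindered C4–C5 bond by cross-coupling, where no stereocentre is at stake, and leaves the ring closure to the unhindered aldehyde carbon C3.

Key step: step 5

Remark: commercial (+)-dihydrocarvone 1 is a mixture of C2 epimers. It is drawn as the major (2R,5R) isomer, and both epimers converge in step 1 because this carbon becomes planar there.

## Steps

Step 1
Reactants: 1 (+)-dihydrocarvone; 2 (R)-(+)-1-phenylethylamine; 3 methyl acrylate
Product: 6 methyl 3-[(1S,4R)-1-methyl-2-oxo-4-(prop-1-en-2-yl)cyclohexyl]propanoate, via ketimine 4 (not isolated), via adduct imine 5 (not isolated)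
Conditions: 1, 2, cat. TsOH, toluene, Dean–Stark, reflux; concentrate; 3, THF, 45 °C; then 20% aq AcOH, rt
Reagents that add atoms: water, O
Why: Asymmetric Michael addition of a chiral imine through its more substituted secondary enamine tautomer in a compact aza-ene-like transition state, so the new bond forms only at the methyl-bearing carbon. The phenyl group of the (R)-auxiliary should screen the β face, so the acrylate enters on the α face, trans to the isopropenyl group, and sets C10 as S; C7 comes unchanged from 1.

Step 2
Reactants: 6 methyl 3-[(1S,4R)-1-methyl-2-oxo-4-(prop-1-en-2-yl)cyclohexyl]propanoate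
Product: 7 methyl 3-[(1S,4R)-1-methyl-4-(prop-1-en-2-yl)-2-(trifluoromethylsulfonyloxy)cyclohex-2-en-1-yl]propanoate
Conditions: KHMDS, THF, −78 °C; PhNTf2, −78 to 0 °C
Reagents that add atoms: N-phenylbis(trifluoromethanesulfonimide), O=S(=O)(N(c1ccccc1)S(=O)(=O)C(F)(F)F)C(F)(F)F
Why: Kinetic enolate formation and O-triflation; C10 is quaternary, so only C6 can be deprotonated and the alkene is fixed at C5=C6. The ketone is markedly more acidic than the ester, and the low temperature should suppress acylation of the enolate by the ester.

Step 3
Reactants: 7 methyl 3-[(1S,4R)-1-methyl-4-(prop-1-en-2-yl)-2-(trifluoromethylsulfonyloxy)cyclohex-2-en-1-yl]propanoate; 8 tributyl(1-ethoxyvinyl)stannane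
Product: 9 methyl 3-[(1S,4R)-2-(1-ethoxyvinyl)-1-methyl-4-(prop-1-en-2-yl)cyclohex-2-en-1-yl]propanoate
Conditions: Pd(PPh3)4 (5 mol %), LiCl, cat. CuI, THF, 65 °C
Reagents that add atoms: none
Why: Stille coupling of an alkenyl triflate with an α-alkoxyvinylstannane, a type that tolerates triflates next to quaternary carbons; it forms C4–C5 and brings in C4 and C15 as a masked acetyl group. The enol ether is kept so that the future ketone is protected in step 4.

Step 4
Reactants: 9 methyl 3-[(1S,4R)-2-(1-ethoxyvinyl)-1-methyl-4-(prop-1-en-2-yl)cyclohex-2-en-1-yl]propanoate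
Product: 11 3-[(1S,4R)-2-acetyl-1-methyl-4-(prop-1-en-2-yl)cyclohex-2-en-1-yl]propanal, via enol ether aldehyde 10 (not isolated)
Conditions: DIBAL-H (1.1 equiv), toluene, −78 °C; then 1 M aq HCl, THF, 0 °C
Reagents that add atoms: water, O
Why: Partial reduction of a methyl ester through the tetrahedral aluminium hemiacetal, which is stable at −78 °C, while the enol ether is inert to hydride. The acidic work-up collapses the hemiacetal and protonates the terminal CH2 of the 2-alkoxydiene, so hydrolysis gives the conjugated methyl ketone without touching C5=C6 or the isopropenyl group.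

Step 5
Reactants: 11 3-[(1S,4R)-2-acetyl-1-methyl-4-(prop-1-en-2-yl)cyclohex-2-en-1-yl]propanal
Product: 12 (1R,4aS,7R)-1-hydroxy-1,4a-dimethyl-7-(prop-1-en-2-yl)-3,4,4a,5,6,7-hexahydronaphthalen-2(1H)-one
Conditions: 3-benzyl-5-(2-hydroxyethyl)-4-methylthiazolium chloride (20 mol %), DBU (40 mol %), t-BuOH, 0.02 M, 40 °C, argon
Reagents that add atoms: none
Why: Intramolecular crossed aldehyde–ketone benzoin reaction under N-heterocyclic carbene catalysis, the closest known type being the carbene-catalysed cyclisation of 1,6-keto aldehydes to 2-hydroxy-2-alkylcyclohexanones. The thiazol-2-ylidene adds to the unhindered aldehyde C3 (the ketone cannot become an acyl anion equivalent), a proton shift gives the nucleophilic enaminol, this attacks the ketone carbon C4, and proton transfer with loss of the carbene releases 12 and regenerates the catalyst. Ring A is closed in a 6-exo-trig mode at C3–C4, with C5=C6, C7 and C10 untouched. The only new stereocentre, C4, is controlled by C7 and C10 together: the pseudo-equatorial isopropenyl group at C7 holds the half-chair of ring B so that C14 is pseudo-axial and the C1–C3 chain lies near the alkene plane, and in the chair-like closure the acetyl methyl group takes the equatorial site while the carbonyl oxygen goes axial on the β face, because the other arrangement would set C15 and C14 1,3-diaxial. The same factor should make 12 the more stable C4 epimer, so any reversibility of the addition works in the same direction. The step needs 1,2- over 1,4-addition: attack at C6 (Stetter mode) would be a 6-endo closure to a bicyclo[3.3.1]nonane from the conformer with chain and isopropenyl group both pseudo-axial, α,β-disubstituted enones are poor Stetter acceptors, and the quaternary C10 twists the acetyl group out of conjugation, which raises the electrophilicity of C4 and lowers that of C6. It also needs the cyclisation to outrun self-condensation of the aldehyde and the base-induced aldol attack of C2 on C4, which dilution, a substoichiometric amidine base and a protic solvent should secure. The isopropenyl group is no acceptor for the enaminol, which is why C12 is carried at the methyl level through this step.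

Step 6
Reactants: 12 (1R,4aS,7R)-1-hydroxy-1,4a-dimethyl-7-(prop-1-en-2-yl)-3,4,4a,5,6,7-hexahydronaphthalen-2(1H)-one
Product: 13 (1R,2S,4aS,7R)-1,4a-dimethyl-7-(prop-1-en-2-yl)-1,2,3,4,4a,5,6,7-octahydronaphthalene-1,2-diol
Conditions: NaBH4, MeOH–CH2Cl2, −78 to −20 °C
Reagents that add atoms: none
Why: Substrate-controlled borohydride reduction of a cyclohexanone: the small hydride should attack C3 axially from the α face, anti to the axial C4–O bond (Felkin–Anh polar model) and away from the β face screened by the 4β-OH and C14. This gives the equatorial 3β-alcohol (3S), cis to the 4-OH, as in the reduction of 4,4-disubstituted 3-keto steroids.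

Step 7
Reactants: 13 (1R,2S,4aS,7R)-1,4a-dimethyl-7-(prop-1-en-2-yl)-1,2,3,4,4a,5,6,7-octahydronaphthalene-1,2-diol; 14 angelic acid
Product: 16 (1R,2S,4aS,7R)-1-hydroxy-1,4a-dimethyl-7-(prop-1-en-2-yl)-1,2,3,4,4a,5,6,7-octahydronaphthalen-2-yl (Z)-2-methylbut-2-enoate, via mixed anhydride 15 (not isolated)
Conditions: 14, 2,4,6-trichlorobenzoyl chloride, Et3N, toluene, rt; then 13, 80 °C
Reagents that add atoms: none
Why: Yamaguchi-type mixed-anhydride esterification run without a nucleophilic catalyst; the alcohol attacks the less hindered angeloyl carbonyl of 15, and only the equatorial secondary 3-OH should react, since the axial tertiary 4-OH is too hindered. Leaving out DMAP avoids the addition–elimination path that turns angelates into tiglates.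

Step 8
Reactants: 16 (1R,2S,4aS,7R)-1-hydroxy-1,4a-dimethyl-7-(prop-1-en-2-yl)-1,2,3,4,4a,5,6,7-octahydronaphthalen-2-yl (Z)-2-methylbut-2-enoate
Product: 18 (1R,2S,4aS,7R)-1-hydroxy-1,4a-dimethyl-7-(3-oxoprop-1-en-2-yl)-1,2,3,4,4a,5,6,7-octahydronaphthalen-2-yl (Z)-2-methylbut-2-enoate, via allylic alcohol 17 (not isolated)
Conditions: SeO2 (0.3 equiv), t-BuOOH (decane), CH2Cl2, 0 °C to rt; filter; activated MnO2, CH2Cl2, rt
Reagents that add atoms: tert-butyl hydroperoxide, CC(C)(C)OO; selenium dioxide (catalytic oxygen carrier), O=[Se]=O
Why: Riley allylic oxidation (ene reaction at the terminal CH2, then [2,3]-shift) of the 1,1-disubstituted alkene, followed by MnO2 oxidation of the primary allylic alcohol, which leaves the tertiary alcohol and the ester alone. C5=C6 offers no hydrogen on C4 or C10 for the usual ene mode, the angelate alkene is electron-poor, and in the preferred rotamer the C7–H bond eclipses C11=C13 and lies in the nodal plane of that π bond, so a hydrogen of the freely rotating methyl group should be taken.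

Step 9
Reactants: 18 (1R,2S,4aS,7R)-1-hydroxy-1,4a-dimethyl-7-(3-oxoprop-1-en-2-yl)-1,2,3,4,4a,5,6,7-octahydronaphthalen-2-yl (Z)-2-methylbut-2-enoate
Product: 19 3β-angeloyloxy-4β-hydroxyeudesma-5,11(13)-dien-12-oic acid
Conditions: NaClO2, NaH2PO4, 2-methyl-2-butene, t-BuOH–H2O, 0 °C to rt
Reagents that add atoms: sodium chlorite, [Na+].[O-]Cl=O
Why: Pinnick oxidation, the standard mild conversion of 2-substituted acroleins into acrylic acids. The buffer and the hypochlorite scavenger protect the alkenes, the tertiary allylic alcohol and the angelate.

Step 10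
Reactants: 19 3β-angeloyloxy-4β-hydroxyeudesma-5,11(13)-dien-12-oic acid
Product: 20 methyl 3β-angeloyloxy-4β-hydroxyeudesma-5,11(13)-dien-12-oate (CNP0283268.1)
Conditions: MeI, K2CO3, DMF, 0 °C to rt
Reagents that add atoms: iodomethane, CI
Why: SN2 O-alkylation of the carboxylate; carbonate is too weak to deprotonate C7–H or the tertiary alcohol. The method avoids diazoalkanes, which could add to the acrylate as 1,3-dipoles.

## Compound list

1 | (+)-dihydrocarvone, (2R,5R)-2-methyl-5-(prop-1-en-2-yl)cyclohexan-1-one | C=C(C)[C@H]1CC(=O)[C@H](C)CC1 | starting material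
2 | (R)-(+)-1-phenylethylamine | C[C@@H](N)c1ccccc1 | starting material
3 | methyl acrylate | C=CC(=O)OC | starting material
4 | (5R)-2-methyl-N-[(1R)-1-phenylethyl]-5-(prop-1-en-2-yl)cyclohexan-1-imine (C2 epimers, in equilibrium with the enamine) | C=C(C)[C@H]1CC(=N[C@H](C)c2ccccc2)C(C)CC1 | intermediate
5 | methyl 3-[(1S,4R)-1-methyl-2-{[(1R)-1-phenylethyl]imino}-4-(prop-1-en-2-yl)cyclohexyl]propanoate | C=C(C)[C@H]1CC(=N[C@H](C)c2ccccc2)[C@](C)(CCC(=O)OC)CC1 | intermediate
6 | methyl 3-[(1S,4R)-1-methyl-2-oxo-4-(prop-1-en-2-yl)cyclohexyl]propanoate | C=C(C)[C@H]1CC(=O)[C@](C)(CCC(=O)OC)CC1 | intermediate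
7 | methyl 3-[(1S,4R)-1-methyl-4-(prop-1-en-2-yl)-2-(trifluoromethylsulfonyloxy)cyclohex-2-en-1-yl]propanoate | C=C(C)[C@H]1C=C(OS(=O)(=O)C(F)(F)F)[C@](C)(CCC(=O)OC)CC1 | intermediate
8 | tributyl(1-ethoxyvinyl)stannane | C=C(OCC)[Sn](CCCC)(CCCC)CCCC | starting material
9 | methyl 3-[(1S,4R)-2-(1-ethoxyvinyl)-1-methyl-4-(prop-1-en-2-yl)cyclohex-2-en-1-yl]propanoate | C=C(C)[C@H]1C=C(C(=C)OCC)[C@](C)(CCC(=O)OC)CC1 | intermediate
10 | 3-[(1S,4R)-2-(1-ethoxyvinyl)-1-methyl-4-(prop-1-en-2-yl)cyclohex-2-en-1-yl]propanal | C=C(C)[C@H]1C=C(C(=C)OCC)[C@](C)(CCC=O)CC1 | intermediate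
11 | 3-[(1S,4R)-2-acetyl-1-methyl-4-(prop-1-en-2-yl)cyclohex-2-en-1-yl]propanal | C=C(C)[C@H]1C=C(C(C)=O)[C@](C)(CCC=O)CC1 | intermediate
12 | (1R,4aS,7R)-1-hydroxy-1,4a-dimethyl-7-(prop-1-en-2-yl)-3,4,4a,5,6,7-hexahydronaphthalen-2(1H)-one | C=C(C)[C@H]1C=C2[C@](C)(CCC(=O)[C@]2(C)O)CC1 | intermediate
13 | (1R,2S,4aS,7R)-1,4a-dimethyl-7-(prop-1-en-2-yl)-1,2,3,4,4a,5,6,7-octahydronaphthalene-1,2-diol | C=C(C)[C@H]1C=C2[C@](C)(CC[C@H](O)[C@]2(C)O)CC1 | intermediate
14 | angelic acid, (Z)-2-methylbut-2-enoic acid | C/C=C(/C)C(=O)O | starting material
15 | angelic 2,4,6-trichlorobenzoic anhydride | C/C=C(/C)C(=O)OC(=O)c1c(Cl)cc(Cl)cc1Cl | intermediate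
16 | (1R,2S,4aS,7R)-1-hydroxy-1,4a-dimethyl-7-(prop-1-en-2-yl)-1,2,3,4,4a,5,6,7-octahydronaphthalen-2-yl (Z)-2-methylbut-2-enoate | C=C(C)[C@H]1C=C2[C@](C)(CC[C@H](OC(=O)/C(C)=C\C)[C@]2(C)O)CC1 | intermediate
17 | (1R,2S,4aS,7R)-1-hydroxy-7-(3-hydroxyprop-1-en-2-yl)-1,4a-dimethyl-1,2,3,4,4a,5,6,7-octahydronaphthalen-2-yl (Z)-2-methylbut-2-enoate | C=C(CO)[C@H]1C=C2[C@](C)(CC[C@H](OC(=O)/C(C)=C\C)[C@]2(C)O)CC1 | intermediate
18 | (1R,2S,4aS,7R)-1-hydroxy-1,4a-dimethyl-7-(3-oxoprop-1-en-2-yl)-1,2,3,4,4a,5,6,7-octahydronaphthalen-2-yl (Z)-2-methylbut-2-enoate | C=C(C=O)[C@H]1C=C2[C@](C)(CC[C@H](OC(=O)/C(C)=C\C)[C@]2(C)O)CC1 | intermediate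
19 | 3β-angeloyloxy-4β-hydroxyeudesma-5,11(13)-dien-12-oic acid | C=C(C(=O)O)[C@H]1C=C2[C@](C)(CC[C@H](OC(=O)/C(C)=C\C)[C@]2(C)O)CC1 | intermediate
20 | methyl 3β-angeloyloxy-4β-hydroxyeudesma-5,11(13)-dien-12-oate (3S,4R,7R,10S) | C=C(C(=O)OC)[C@H]1C=C2[C@](C)(CC[C@H](OC(=O)/C(C)=C\C)[C@]2(C)O)CC1 | target

## Step count and least certain steps

Total step count: 10. Longest linear sequence: 10 steps, from 1 to 20. Compounds 2, 3, 8 and 14 are commercial and enter directly.

**Step 5 (key step).**
- Risk: the most likely failure is insufficient facial discrimination at the acetyl carbonyl. The bias rests on conformational preferences of moderate size (isopropenyl group pseudo-equatorial, avoidance of a 1,3-diaxial methyl pair). Second, addition to a hindered ketone may be slow, which would give room to the base-induced aldol closure of C2 onto C4 or to self-condensation of the aldehyde.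
- Response: the matched enantiomer of a chiral aminoindanol-derived triazolium salt may be used to reinforce the facial bias.

**Step 8.**
- Risk: the ene step may abstract the doubly allylic C7–H, which would lead to oxygenation at C7. The acidic selenium species may also ionise the tertiary allylic alcohol.
- Fallback: this replaces the pericyclic selenium chemistry with an ionic chlorination in a buffered two-phase medium, sets out from 16 and comes back at 18. Hypochlorous acid generated in situ (Ca(OCl)2, CO2, CH2Cl2–H2O, 0 °C) would convert the isopropenyl group into the allylic chloride F1, by proton loss from the methyl group of the chloronium ion. C5=C6 has no hydrogen on C4 or C10 for this ene-type process. N-Methylmorpholine N-oxide in acetonitrile would then oxidise F1 to 18.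

**Step 1.**
- Risk: the auxiliary must override the intrinsic preference of the ring for axial attack cis to the isopropenyl group, so facial selectivity at C10 may erode. Slow addition to the acrylate may also allow reaction through the less substituted enamine.
- Fallback: this moves to catalyst-controlled enolate allylation, sets out from 1 and comes back at 11.
  - TMSCl, NaI and Et3N in acetonitrile would give the more substituted silyl enol ether F2.
  - Pd2(dba)3, (S)-t-BuPHOX, diallyl carbonate and Bu4N[Ph3SiF2] would give the allyl ketone F3, in which the allyl group supplies C1–C3.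
  - KHMDS and PhNTf2 would give the alkenyl triflate F4.
  - Carbonylative Stille coupling (Pd(PPh3)4, LiCl, CO, Me4Sn) would give the allyl enone F5.
  - A nitrite-modified aldehyde-selective Wacker oxidation (PdCl2(PhCN)2, CuCl2, AgNO2, O2, t-BuOH–MeNO2), to which 1,1-disubstituted alkenes are inert, would give 11.

**Step 7.**
- Risk: the angeloyl unit may isomerise from Z to E during a slow acylation at 80 °C, or the hydroxyl group next to the fully substituted C4 may convert incompletely.
- Fallback: this builds the Z alkene after the ester bond, sets out from 13 and comes back at 16. Acylation of 13 with 2-[bis(2,2,2-trifluoroethoxy)phosphoryl]propanoic acid (EDC, DMAP, CH2Cl2; no alkene is present to isomerise) would give the phosphonate ester F6. Still–Gennari olefination (KHMDS, 18-crown-6, THF, −78 °C, acetaldehyde) would then give the Z-trisubstituted ester 16.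

## Further compounds

F1 | step 8 | (1R,2S,4aS,7R)-7-(3-chloroprop-1-en-2-yl)-1-hydroxy-1,4a-dimethyl-1,2,3,4,4a,5,6,7-octahydronaphthalen-2-yl (Z)-2-methylbut-2-enoate | C=C(CCl)[C@H]1C=C2[C@](C)(CC[C@H](OC(=O)/C(C)=C\C)[C@]2(C)O)CC1
F2 | step 1 | trimethyl{[(5R)-2-methyl-5-(prop-1-en-2-yl)cyclohex-1-en-1-yl]oxy}silane | C=C(C)[C@H]1CC(O[Si](C)(C)C)=C(C)CC1
F3 | step 1 | (2S,5R)-2-allyl-2-methyl-5-(prop-1-en-2-yl)cyclohexan-1-one | C=C(C)[C@H]1CC(=O)[C@](C)(CC=C)CC1
F4 | step 1 | (3R,6S)-6-allyl-6-methyl-3-(prop-1-en-2-yl)cyclohex-1-en-1-yl trifluoromethanesulfonate | C=C(C)[C@H]1C=C(OS(=O)(=O)C(F)(F)F)[C@](C)(CC=C)CC1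
F5 | step 1 | 1-[(3R,6S)-6-allyl-6-methyl-3-(prop-1-en-2-yl)cyclohex-1-en-1-yl]ethan-1-one | C=C(C)[C@H]1C=C(C(C)=O)[C@](C)(CC=C)CC1
F6 | step 7 | (1R,2S,4aS,7R)-1-hydroxy-1,4a-dimethyl-7-(prop-1-en-2-yl)-1,2,3,4,4a,5,6,7-octahydronaphthalen-2-yl 2-[bis(2,2,2-trifluoroethoxy)phosphoryl]propanoate | C=C(C)[C@H]1C=C2[C@](C)(CC[C@H](OC(=O)C(C)P(=O)(OCC(F)(F)F)OCC(F)(F)F)[C@]2(C)O)CC1
A1 | alternative 1 | (+)-α-cyperone, (4aS,7R)-1,4a-dimethyl-7-(prop-1-en-2-yl)-4,4a,5,6,7,8-hexahydronaphthalen-2(3H)-one | C=C(C)[C@H]1CC2=C(C)C(=O)CC[C@]2(C)CC1
A2 | alternative 2 | 3-[(2S)-2-(2-bromoethyl)-3-methylbut-3-en-1-yl]-2,4-dimethylphenol | C=C(C)[C@H](CCBr)Cc1c(C)ccc(O)c1C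
A3 | alternative 2 | (4aS,7R)-1,4a-dimethyl-7-(prop-1-en-2-yl)-5,6,7,8-tetrahydronaphthalen-2(4aH)-one | C=C(C)[C@H]1CC2=C(C)C(=O)C=C[C@]2(C)CC1
A4 | alternative 3 | (3S)-3-(tert-butyldimethylsilyloxy)-5-[(1S,4R)-2-iodo-1-methyl-4-(prop-1-en-2-yl)cyclohex-2-en-1-yl]pentan-2-one | C=C(C)[C@H]1C=C(I)[C@](C)(CC[C@H](O[Si](C)(C)C(C)(C)C)C(C)=O)CC1
A5 | alternative 3 | (1R,2S,4aS,7R)-2-(tert-butyldimethylsilyloxy)-1,4a-dimethyl-7-(prop-1-en-2-yl)-1,2,3,4,4a,5,6,7-octahydronaphthalen-1-ol | C=C(C)[C@H]1C=C2[C@](C)(CC[C@H](O[Si](C)(C)C(C)(C)C)[C@]2(C)O)CC1
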